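## Structural features

The target is a linear chain of eight oxygenated benzene rings, A to H, joined only by seven diaryl ether oxygens. It carries twenty-one free phenolic hydroxyls and has no stereocentre and no ring-to-ring carbon–carbon bond. Rings B, D and F are para-linked units: the preceding ring's oxygen on C1, the following ring's oxygen on C4, and hydroxyls on C3 and C5, so the C4 oxygen is flanked on both sides. Rings C, E and G are ortho-linked pentaoxygenated units with ether oxygens on the neighbouring carbons C1 and C6 and hydroxyls on C3, C4 and C5. Ring A is a 2,4,6-trihydroxyphenyl end group and ring H a 3,4,5-trihydroxyphenyl end group. The pyrogallol- and phloroglucinol-type rings oxidise very easily, so every hydroxyl has to stay masked as an alkyl ether until the last step. The real difficulty is that each of the seven ethers has one carbon flanked by two oxygen substituents, and the rings are too electron-rich for nucleophilic aromatic substitution unless a temporary activating group is present. The key step exploits the pattern of ring B (ring A oxygen on C1, hydroxyl on C3, ring C oxygen on C4, hydroxyl on C5): C3 to C6 can come from a cyclobutenone that already carries the ring C oxygen, and C1 and C2 from an alkyne that already carries the ring A oxygen.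

## Logic of the disconnections

37 is traced back to 36 by cutting the twenty-one oxygen–alkyl bonds. The free polyphenol would not survive any coupling or chromatography, whereas 36 is a neutral, oxidation-stable compound. The forward demand is one exhaustive dealkylation that leaves the seven diaryl ethers untouched.

36 is cut at the bond between C6 of ring C and the oxygen on C1 of ring D, giving 21 and 35. This is a three-ring plus five-ring union. It is the one ether whose hindered carbon cannot be activated by a formyl group, because ring C is committed to ring B through the key step. The forward step must therefore substitute a bromide flanked by an aryloxy and a methoxy group, and for that reason 21 carries no free hydroxyl and 35 no halogen.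

21 goes back to 20 by cutting the O–CH3 bond on C3 of ring B. The hydroxyl that the benzannulation liberates would otherwise compete as a nucleophile in the union.

20 is cut at C2–C3 and C6–C1 of ring B, giving 8 and 15. Both ether oxygens of ring B sit where arylation is weakest: the ring A side is a phenol between two methoxy groups, and C4 of ring B lies between two oxygens. Building ring B from pieces that already hold these oxygens avoids both arylations and reduces a three-ring ether to two monocyclic aryl ethers. The forward step needs one alkyne orientation and thermal tolerance of the aryl bromide, and it is run at the three-ring stage on inexpensive material.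

8 is cut across its four-membered ring into the ketene 7 (from 5) and 6. 5 comes from 4, 4 from 2 and 3 by cutting the O–CH2 bond, and 2 from 1 by cutting C–Br. Each forward step is a standard operation on a monocyclic arene; the cycloaddition needs the ketene to be trapped by 6 faster than it dimerises.

15 goes back to 12 and then to 9 and 10. The two alkyne carbons come from 10, so the hindered oxygen of ring A is alkylated, never arylated.

35 is taken apart one ring at a time: 35 from 33, 33 from 32 and 26; 32 from 30, 30 from 29 and 22; 29 from 27, 27 from 25 and 26; 25 from 23, 23 from 1 and 22. Each cut is the ether bond at the carbon that bore bromine, followed by formyl-for-hydroxyl exchange. The formyl group of 22 (ortho to bromine) or 26 (para to bromine) activates the hindered C–Br bond and is the latent oxygen of the next ether. The forward demand is aryl rather than hydride migration in each oxidation. A variant that reuses one brominated two-ring aldehyde twice would save two steps, but it would add two more couplings at unactivated, hindered bromides and was not adopted.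

## Other disconnections considered

Alternative 1: The cut is the bond from the ring F oxygen to C1 of ring G together with the C6–I bond of ring G. In the forward direction the phenoxide of the six-ring phenol A2 would add to the aryne A4, released by fluoride from the silyl triflate A3, and the aryl anion would be intercepted by an electrophilic iodine source to give A1. In its favour, arynes accept hindered nucleophiles such as the ring F oxygen, the methoxy group next to the triple bond directs the oxygen to the distal carbon, and two bonds form in one metal-free step. It also delivers an iodide, which is a better handle for the next copper coupling than the bromide of 21; on that point it is superior. Against it, the aryl anion must be iodinated in competition with protonation, and electrophilic iodine would also attack the phloroglucinol-type CH positions and the phenoxide of A2. The step would be run on a six-ring substrate, solves one junction only, and leaves rings A to C to other chemistry. Compared with the chosen plan, it is a polar addition to a strained alkyne where the chosen step is a pericyclic cascade, and it adds a ring in one step where the chosen route needs two (coupling, oxidation). Every later ring would then need a coupling at an unactivated, hindered halide, which the chosen plan confines to step 17.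

Alternative 2: The cut is the bond in ring A between the ether-bearing carbon and a neighbouring hydroxyl-bearing carbon. In the forward direction the dioxo ester A6 would undergo an intramolecular Claisen condensation of C6 onto the ester carbon to give A5. In its favour, the ring A to ring B ether comes from O-alkylation of an unhindered phenol, the same principle as in the chosen plan and equal to it. The reagents are cheap and involve no organolithium, ketene or sealed-tube thermolysis, so it is operationally simpler than steps 4 to 7; on that point it is better. Against it, the carbanion needed at C6 is the least acidic of the three methylene sites, and 3,5-dioxo esters tend to close through oxygen to a pyranone such as A7. A5 is an air-sensitive triol that must be capped at once, and after debenzylation the ring B oxygen at C4 is a phenol between two methoxy groups that still has to be arylated by a ring C electrophile. Compared with the chosen plan, it builds only the terminal ring and one ether, whereas step 7 sets both ethers of ring B. Step count to a two-ring unit is similar, but the route to a three-ring unit is longer and ends in the hindered arylation that step 7 avoids.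

Alternative 3: The cut is the C1–C6 bond of ring E. In the forward direction the cyclobutenone A9, made from A10 by addition of a (Z)-2-aryloxyvinyl metal reagent and O-methylation, would open on heating to a dienylketene, close by 6π electrocyclisation and tautomerise to A8. In its favour, squarate ring expansions are the best documented of the cyclobutenone-to-arene reactions and place four contiguous oxygens without regiochemical ambiguity; on precedent it is stronger than step 7. The ring D to ring E ether again comes from a vinyl ether and not from an arylation (equal in principle), and the free hydroxyl appears exactly on C6 of ring E. Against it, the vinyl metal reagent must be Z (the E isomer cannot cyclise) and can lose aryloxide by β-elimination. The next ether from A8 requires arylation of a phenol flanked by an aryloxy and a methoxy group. After debenzylation, ring D must still be joined to a hindered ring C halide as in step 17. Compared with the chosen plan, it constructs the ortho-linked rings whereas step 7 constructs a para-linked ring, so the two are complementary. Each pentaoxygenated ring would cost a squarate sequence of at least three steps plus the vinyl reagent, against two steps per ring from a purchased bromobenzaldehyde here.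

Key step: step 7

Remark: 1, 3, 6 (hexane solution), 9, 10, 22 and 26 are taken as purchased; mapping the atoms of 8 and 15 onto 20 (ketene carbon to C3 of ring B, alkyne carbons to C1 and C2) shows the three structures to be mutually consistent, so they are used unchanged, and the ethyl ether that 6 leaves on ring B is carried to the last step.

## Route

Step 1
Reactants: 1 3,4,5-trimethoxyphenol
Product: 2 2-bromo-3,4,5-trimethoxyphenol
Conditions: NBS (1.0 equiv), CH2Cl2, −78 → 0 °C
Reagents that add atoms: N-bromosuccinimide, O=C1CCC(=O)N1Br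
Why: Electrophilic aromatic bromination; the two free ring positions of 1 are equivalent (ortho to OH, next to OMe), so one equivalent of NBS at low temperature should give a single monobromide, and the first bromine slows a second substitution.

Step 2
Reactants: 2 2-bromo-3,4,5-trimethoxyphenol; 3 bromoacetic acid
Product: 4 (2-bromo-3,4,5-trimethoxyphenoxy)acetic acid
Conditions: NaH (2.2 equiv), THF, 0 °C → reflux; then 1 M HCl
Reagents that add atoms: none
Why: Williamson ether synthesis; the sodium phenoxide displaces bromide from sodium bromoacetate (SN2 at a primary α-halo carboxylate) and acidification releases the aryloxyacetic acid.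

Step 3
Reactants: 4 (2-bromo-3,4,5-trimethoxyphenoxy)acetic acid
Product: 5 (2-bromo-3,4,5-trimethoxyphenoxy)acetyl chloride
Conditions: (COCl)2 (1.5 equiv), DMF (cat.), CH2Cl2, 0 °C → rt
Reagents that add atoms: oxalyl chloride, ClC(=O)C(=O)Cl
Why: Standard acid chloride formation through the chloroiminium species from DMF; aryl ethers and the aryl bromide are inert, and the crude chloride is used directly.

Step 4
Reactants: 5 (2-bromo-3,4,5-trimethoxyphenoxy)acetyl chloride; 6 ethoxyacetylene
Product: 8 4-(2-bromo-3,4,5-trimethoxyphenoxy)-3-ethoxycyclobut-2-en-1-one (racemic), via aryloxyketene 7 (not isolated)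
Conditions: 6 (3 equiv), Et3N (1.2 equiv, slow addition), CH2Cl2, 0 °C → rt
Reagents that add atoms: none
Why: Dehydrochlorination gives ketene 7, which undergoes a thermal ketene–ynol ether [2+2] cycloaddition with 6; the ketene carbonyl carbon bonds to the unsubstituted alkyne carbon, which places OEt on C3 and the aryloxy group on C4. C4 forms as a racemate, which is immaterial because it becomes an sp2 carbon of ring B in step 7.

Step 5
Reactants: 9 2,4,6-trimethoxyphenol; 10 trichloroethylene
Product: 12 2-{[(E)-1,2-dichloroethenyl]oxy}-1,3,5-trimethoxybenzene, via dichloroacetylene 11 (not isolated)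
Conditions: K2CO3 (2 equiv), DMF, 70 °C, Ar
Reagents that add atoms: none
Why: Base eliminates HCl from 10 to give 11 in low stationary concentration; anti addition of the phenoxide of 9 and protonation should give the (E)-dichlorovinyl ether, the established route from phenols to aryl 1,2-dichlorovinyl ethers.

Step 6
Reactants: 12 2-{[(E)-1,2-dichloroethenyl]oxy}-1,3,5-trimethoxybenzene
Product: 15 2-(ethynyloxy)-1,3,5-trimethoxybenzene, via chloroalkyne 13 (not isolated), via lithium acetylide 14 (not isolated)
Conditions: n-BuLi (2.2 equiv), THF, −78 → −40 °C; MeOH, −78 °C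
Reagents that add atoms: none
Why: Dehydrochlorination to 13, lithium–chlorine exchange to 14 and cold protonation form the known sequence from dichlorovinyl ethers to terminal ynol ethers; the two flanking methoxy groups shield the ynol ether, which is used promptly in step 7.

Step 7
Reactants: 8 4-(2-bromo-3,4,5-trimethoxyphenoxy)-3-ethoxycyclobut-2-en-1-one; 15 2-(ethynyloxy)-1,3,5-trimethoxybenzene
Product: 20 2-(2-bromo-3,4,5-trimethoxyphenoxy)-3-ethoxy-5-(2,4,6-trimethoxyphenoxy)phenol (three-ring phenol ABC), via vinylketene 16 (not isolated), via vinylcyclobutenone 17 (not isolated), via dienylketene 18 (not isolated), via cyclohexadienone 19 (not isolated)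
Conditions: 15 (1.5 equiv), toluene, 80 → 110 °C, sealed tube, Ar; then K2CO3, MeOH, rt
Reagents that add atoms: none
Why: Heating opens 8 by a 4π electrocyclic cleavage of the C1–C4 bond, the aryloxy group rotating outward, to give vinylketene 16. 16 adds to 15 in a ketene–alkyne [2+2] cycloaddition that forms C2–C3 and C6–C1 of the future ring B and gives 17. 17 opens again to dienylketene 18, which closes ring B by a thermal 6π electrocyclisation between the ketene carbon (C3) and the aryloxy-bearing terminus (C4) to give 19, and enolisation gives phenol 20. The closest known reaction type is the Danheiser benzannulation of cyclobutenones with alkoxy- and siloxyalkynes to resorcinol monoethers. No stereocentre is created: the centre of 8 and the sp3 carbons of 17 and 19 all end as sp2 ring carbons. The selectivity needed is the orientation of the alkyne; the oxygen lone pair makes the unsubstituted carbon of 15 the nucleophilic one, so it bonds to the electrophilic ketene carbon and the ring A oxygen ends meta to the new hydroxyl and para to the ring C oxygen. Excess 15 is used to outrun ketene dimerisation and acylation of 20 by 16, and any aryl ester formed in that way is cleaved by the K2CO3/MeOH treatment. The aryl bromide and the aryl and ethyl ethers are inert to neutral thermolysis.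

Step 8
Reactants: 20 three-ring phenol ABC
Product: 21 2-(2-bromo-3,4,5-trimethoxyphenoxy)-1-ethoxy-3-methoxy-5-(2,4,6-trimethoxyphenoxy)benzene (three-ring bromide ABC)
Conditions: MeI, K2CO3, acetone, reflux
Reagents that add atoms: iodomethane, CI
Why: Williamson O-methylation of the only free hydroxyl, so that 21 enters the union with no competing nucleophile.

Step 9
Reactants: 1 3,4,5-trimethoxyphenol; 22 2-bromo-3,4,5-trimethoxybenzaldehyde
Product: 23 3,4,5-trimethoxy-2-(3,4,5-trimethoxyphenoxy)benzaldehyde (two-ring aldehyde GH)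
Conditions: CuI (10 mol %), picolinic acid (20 mol %), K3PO4, DMSO, 90 °C
Reagents that add atoms: none
Why: Copper-catalysed Ullmann-type O-arylation; the C–Br bond of 22 is activated by the ortho formyl group and 1 has no ortho substituent, and the formyl group is the latent C1 oxygen of ring G.

Step 10
Reactants: 23 two-ring aldehyde GH
Product: 25 3,4,5-trimethoxy-2-(3,4,5-trimethoxyphenoxy)phenol (two-ring phenol GH), via aryl formate 24 (not isolated)
Conditions: mCPBA (1.3 equiv), CH2Cl2, 0 °C → rt; aq NaHCO3 wash; K2CO3 (cat.), MeOH, rt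
Reagents that add atoms: 3-chloroperbenzoic acid, OOC(=O)c1cccc(Cl)c1
Why: Baeyer–Villiger (Dakin-type) oxidation; the aryl group, carrying a para methoxy and an ortho aryloxy donor, should migrate in preference to hydride to give formate 24, which methanolysis cleaves to the phenol.

Step 11
Reactants: 25 two-ring phenol GH; 26 4-bromo-3,5-dimethoxybenzaldehyde
Product: 27 3,5-dimethoxy-4-[3,4,5-trimethoxy-2-(3,4,5-trimethoxyphenoxy)phenoxy]benzaldehyde (three-ring aldehyde FGH)
Conditions: CuI (10 mol %), picolinic acid (20 mol %), K3PO4, DMSO, 90 °C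
Reagents that add atoms: none
Why: Ullmann-type O-arylation; the bromide of 26 lies between two methoxy groups but is activated by the para formyl group, and the nucleophile has only one ortho substituent.

Step 12
Reactants: 27 three-ring aldehyde FGH
Product: 29 3,5-dimethoxy-4-[3,4,5-trimethoxy-2-(3,4,5-trimethoxyphenoxy)phenoxy]phenol (three-ring phenol FGH), via aryl formate 28 (not isolated)
Conditions: mCPBA (1.3 equiv), CH2Cl2, 0 °C → rt; aq NaHCO3 wash; K2CO3 (cat.), MeOH, rt
Reagents that add atoms: 3-chloroperbenzoic acid, OOC(=O)c1cccc(Cl)c1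
Why: Baeyer–Villiger oxidation of a 3,4,5-trioxygenated benzaldehyde, a substrate type known to give the phenol through aryl migration; methanolysis removes the formyl group.

Step 13
Reactants: 29 three-ring phenol FGH; 22 2-bromo-3,4,5-trimethoxybenzaldehyde
Product: 30 2-{3,5-dimethoxy-4-[3,4,5-trimethoxy-2-(3,4,5-trimethoxyphenoxy)phenoxy]phenoxy}-3,4,5-trimethoxybenzaldehyde (four-ring aldehyde EFGH)
Conditions: CuI (10 mol %), picolinic acid (20 mol %), K3PO4, DMSO, 90 °C
Reagents that add atoms: none
Why: Same Ullmann-type coupling as step 9; the nucleophile is an unhindered phenol and the bromide is activated by the ortho formyl group.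

Step 14
Reactants: 30 four-ring aldehyde EFGH
Product: 32 2-{3,5-dimethoxy-4-[3,4,5-trimethoxy-2-(3,4,5-trimethoxyphenoxy)phenoxy]phenoxy}-3,4,5-trimethoxyphenol (four-ring phenol EFGH), via aryl formate 31 (not isolated)
Conditions: mCPBA (1.3 equiv), CH2Cl2, 0 °C → rt; aq NaHCO3 wash; K2CO3 (cat.), MeOH, rt
Reagents that add atoms: 3-chloroperbenzoic acid, OOC(=O)c1cccc(Cl)c1
Why: Baeyer–Villiger oxidation as in step 10; the para methoxy and ortho aryloxy groups favour aryl migration.

Step 15
Reactants: 32 four-ring phenol EFGH; 26 4-bromo-3,5-dimethoxybenzaldehyde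
Product: 33 five-ring aldehyde DEFGH (4-aryloxy-3,5-dimethoxybenzaldehyde whose aryloxy group is the EFGH chain of 32 bound through C1 of ring E)
Conditions: CuI (10 mol %), picolinic acid (20 mol %), K3PO4, DMSO, 90 °C
Reagents that add atoms: none
Why: Same Ullmann-type coupling as step 11; the para formyl group activates the hindered bromide.

Step 16
Reactants: 33 five-ring aldehyde DEFGH
Product: 35 five-ring phenol DEFGH (hydroxyl on C1 of ring D), via aryl formate 34 (not isolated)
Conditions: mCPBA (1.3 equiv), CH2Cl2, 0 °C → rt; aq NaHCO3 wash; K2CO3 (cat.), MeOH, rt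
Reagents that add atoms: 3-chloroperbenzoic acid, OOC(=O)c1cccc(Cl)c1
Why: Baeyer–Villiger oxidation as in step 12, giving the only free hydroxyl of the five-ring fragment.

Step 17
Reactants: 21 three-ring bromide ABC; 35 five-ring phenol DEFGH
Product: 36 eight-ring ether ABCDEFGH with twenty methyl ethers and one ethyl ether (on C5 of ring B)
Conditions: 21 (1.2 equiv), CuI (20 mol %), picolinic acid (40 mol %), K3PO4, DMSO, 110 °C
Reagents that add atoms: none
Why: Copper-catalysed O-arylation of the unhindered phenol 35 with the bromide on C6 of ring C; this is the one coupling at a halide without an activating group, run with a ligand system developed for hindered diaryl ethers. 21 has no free hydroxyl and 35 no halogen, so only one ether can form.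

Step 18
Reactants: 36 eight-ring ether ABCDEFGH
Product: 37 CNP0206369.0 (target)
Conditions: BBr3 (60 equiv), CH2Cl2, −78 °C → rt; MeOH then H2O, Ar
Reagents that add atoms: none
Why: Lewis acid cleavage of all twenty methyl ethers and the ethyl ether through aryloxyboron species that hydrolyse on work-up; diaryl ether bonds are not cleaved because neither aryl carbon is open to bromide attack.

## Compound list

1 | 3,4,5-trimethoxyphenol | COc1cc(O)cc(OC)c1OC | starting material
2 | 2-bromo-3,4,5-trimethoxyphenol | COc1cc(O)c(Br)c(OC)c1OC | intermediate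
3 | bromoacetic acid | OC(=O)CBr | starting material
4 | (2-bromo-3,4,5-trimethoxyphenoxy)acetic acid | COc1cc(OCC(=O)O)c(Br)c(OC)c1OC | intermediate
5 | (2-bromo-3,4,5-trimethoxyphenoxy)acetyl chloride | COc1cc(OCC(=O)Cl)c(Br)c(OC)c1OC | intermediate
6 | ethoxyacetylene | CCOC#C | starting material
7 | (2-bromo-3,4,5-trimethoxyphenoxy)ketene | COc1cc(OC=C=O)c(Br)c(OC)c1OC | intermediate
8 | 4-(2-bromo-3,4,5-trimethoxyphenoxy)-3-ethoxycyclobut-2-en-1-one (racemic) | CCOC1=CC(=O)C1Oc1cc(OC)c(OC)c(OC)c1Br | intermediate
9 | 2,4,6-trimethoxyphenol | COc1cc(OC)c(O)c(OC)c1 | starting material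
10 | trichloroethylene | ClC=C(Cl)Cl | starting material
11 | dichloroacetylene | ClC#CCl | intermediate
12 | 2-{[(E)-1,2-dichloroethenyl]oxy}-1,3,5-trimethoxybenzene | Cl/C=C(/Cl)Oc1c(OC)cc(OC)cc1OC | intermediate
13 | 2-[(chloroethynyl)oxy]-1,3,5-trimethoxybenzene | ClC#COc1c(OC)cc(OC)cc1OC | intermediate
14 | lithium 2-(2,4,6-trimethoxyphenoxy)ethynide | [Li]C#COc1c(OC)cc(OC)cc1OC | intermediate
15 | 2-(ethynyloxy)-1,3,5-trimethoxybenzene | C#COc1c(OC)cc(OC)cc1OC | intermediate
16 | (3Z)-4-(2-bromo-3,4,5-trimethoxyphenoxy)-3-ethoxybuta-1,3-dien-1-one | O=C=C/C(OCC)=C/Oc1cc(OC)c(OC)c(OC)c1Br | intermediate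
17 | 4-[(Z)-2-(2-bromo-3,4,5-trimethoxyphenoxy)-1-ethoxyethenyl]-3-(2,4,6-trimethoxyphenoxy)cyclobut-2-en-1-one (racemic) | O=C1C=C(Oc2c(OC)cc(OC)cc2OC)C1/C(OCC)=C/Oc1cc(OC)c(OC)c(OC)c1Br | intermediate
18 | (3E,5Z)-6-(2-bromo-3,4,5-trimethoxyphenoxy)-5-ethoxy-3-(2,4,6-trimethoxyphenoxy)hexa-1,3,5-trien-1-one | O=C=C/C(Oc1c(OC)cc(OC)cc1OC)=C\C(OCC)=C\Oc1cc(OC)c(OC)c(OC)c1Br | intermediate
19 | 6-(2-bromo-3,4,5-trimethoxyphenoxy)-5-ethoxy-3-(2,4,6-trimethoxyphenoxy)cyclohexa-2,4-dien-1-one (racemic) | O=C1C=C(Oc2c(OC)cc(OC)cc2OC)C=C(OCC)C1Oc1cc(OC)c(OC)c(OC)c1Br | intermediate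
20 | 2-(2-bromo-3,4,5-trimethoxyphenoxy)-3-ethoxy-5-(2,4,6-trimethoxyphenoxy)phenol (three-ring phenol ABC) | CCOc1cc(Oc2c(OC)cc(OC)cc2OC)cc(O)c1Oc1cc(OC)c(OC)c(OC)c1Br | intermediate
21 | 2-(2-bromo-3,4,5-trimethoxyphenoxy)-1-ethoxy-3-methoxy-5-(2,4,6-trimethoxyphenoxy)benzene (three-ring bromide ABC) | CCOc1cc(Oc2c(OC)cc(OC)cc2OC)cc(OC)c1Oc1cc(OC)c(OC)c(OC)c1Br | intermediate
22 | 2-bromo-3,4,5-trimethoxybenzaldehyde | O=Cc1cc(OC)c(OC)c(OC)c1Br | starting material
23 | 3,4,5-trimethoxy-2-(3,4,5-trimethoxyphenoxy)benzaldehyde (two-ring aldehyde GH) | O=Cc1cc(OC)c(OC)c(OC)c1Oc1cc(OC)c(OC)c(OC)c1 | intermediate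
24 | 3,4,5-trimethoxy-2-(3,4,5-trimethoxyphenoxy)phenyl formate | O=COc1cc(OC)c(OC)c(OC)c1Oc1cc(OC)c(OC)c(OC)c1 | intermediate
25 | 3,4,5-trimethoxy-2-(3,4,5-trimethoxyphenoxy)phenol (two-ring phenol GH) | Oc1cc(OC)c(OC)c(OC)c1Oc1cc(OC)c(OC)c(OC)c1 | intermediate
26 | 4-bromo-3,5-dimethoxybenzaldehyde | O=Cc1cc(OC)c(Br)c(OC)c1 | starting material
27 | 3,5-dimethoxy-4-[3,4,5-trimethoxy-2-(3,4,5-trimethoxyphenoxy)phenoxy]benzaldehyde (three-ring aldehyde FGH) | O=Cc1cc(OC)c(Oc2cc(OC)c(OC)c(OC)c2Oc2cc(OC)c(OC)c(OC)c2)c(OC)c1 | intermediate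
28 | 3,5-dimethoxy-4-[3,4,5-trimethoxy-2-(3,4,5-trimethoxyphenoxy)phenoxy]phenyl formate | O=COc1cc(OC)c(Oc2cc(OC)c(OC)c(OC)c2Oc2cc(OC)c(OC)c(OC)c2)c(OC)c1 | intermediate
29 | 3,5-dimethoxy-4-[3,4,5-trimethoxy-2-(3,4,5-trimethoxyphenoxy)phenoxy]phenol (three-ring phenol FGH) | Oc1cc(OC)c(Oc2cc(OC)c(OC)c(OC)c2Oc2cc(OC)c(OC)c(OC)c2)c(OC)c1 | intermediate
30 | 2-{3,5-dimethoxy-4-[3,4,5-trimethoxy-2-(3,4,5-trimethoxyphenoxy)phenoxy]phenoxy}-3,4,5-trimethoxybenzaldehyde (four-ring aldehyde EFGH) | O=Cc1cc(OC)c(OC)c(OC)c1Oc1cc(OC)c(Oc2cc(OC)c(OC)c(OC)c2Oc2cc(OC)c(OC)c(OC)c2)c(OC)c1 | intermediate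
31 | 2-{3,5-dimethoxy-4-[3,4,5-trimethoxy-2-(3,4,5-trimethoxyphenoxy)phenoxy]phenoxy}-3,4,5-trimethoxyphenyl formate | O=COc1cc(OC)c(OC)c(OC)c1Oc1cc(OC)c(Oc2cc(OC)c(OC)c(OC)c2Oc2cc(OC)c(OC)c(OC)c2)c(OC)c1 | intermediate
32 | 2-{3,5-dimethoxy-4-[3,4,5-trimethoxy-2-(3,4,5-trimethoxyphenoxy)phenoxy]phenoxy}-3,4,5-trimethoxyphenol (four-ring phenol EFGH) | Oc1cc(OC)c(OC)c(OC)c1Oc1cc(OC)c(Oc2cc(OC)c(OC)c(OC)c2Oc2cc(OC)c(OC)c(OC)c2)c(OC)c1 | intermediate
33 | five-ring aldehyde DEFGH (formyl on C1 of ring D, all hydroxyls as methyl ethers) | O=Cc1cc(OC)c(Oc2cc(OC)c(OC)c(OC)c2Oc2cc(OC)c(Oc3cc(OC)c(OC)c(OC)c3Oc3cc(OC)c(OC)c(OC)c3)c(OC)c2)c(OC)c1 | intermediate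
34 | five-ring aryl formate DEFGH (formyloxy on C1 of ring D) | O=COc1cc(OC)c(Oc2cc(OC)c(OC)c(OC)c2Oc2cc(OC)c(Oc3cc(OC)c(OC)c(OC)c3Oc3cc(OC)c(OC)c(OC)c3)c(OC)c2)c(OC)c1 | intermediate
35 | five-ring phenol DEFGH (hydroxyl on C1 of ring D) | Oc1cc(OC)c(Oc2cc(OC)c(OC)c(OC)c2Oc2cc(OC)c(Oc3cc(OC)c(OC)c(OC)c3Oc3cc(OC)c(OC)c(OC)c3)c(OC)c2)c(OC)c1 | intermediate
36 | eight-ring ether ABCDEFGH, twenty methyl ethers and one ethyl ether on C5 of ring B | COc1cc(OC)c(Oc2cc(OCC)c(Oc3cc(OC)c(OC)c(OC)c3Oc3cc(OC)c(Oc4cc(OC)c(OC)c(OC)c4Oc4cc(OC)c(Oc5cc(OC)c(OC)c(OC)c5Oc5cc(OC)c(OC)c(OC)c5)c(OC)c4)c(OC)c3)c(OC)c2)c(OC)c1 | intermediate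
37 | CNP0206369.0 | Oc1cc(O)c(Oc2cc(O)c(Oc3cc(O)c(O)c(O)c3Oc3cc(O)c(Oc4cc(O)c(O)c(O)c4Oc4cc(O)c(Oc5cc(O)c(O)c(O)c5Oc5cc(O)c(O)c(O)c5)c(O)c4)c(O)c3)c(O)c2)c(O)c1 | target

## Step count and least certain steps

Total: 18 steps. Longest linear sequence: 10 steps (steps 9 to 18); the branch through the key step is 8 steps (steps 1 to 4, 7, 8, 17, 18).

Step 7 (key step). The donor groups of 8 make vinylketene 16 electron-rich, so its [2+2] addition to 15 may be slower than ketene dimerisation, capture of 16 by the product phenol, or thermal decay of the terminal ynol ether. The fallback makes the three-ring bromide by ether couplings alone; it sets out from 1 and 26 and comes back at 37. Copper-catalysed coupling of 1 with 26 under the conditions of step 11 would give 3,5-dimethoxy-4-(3,4,5-trimethoxyphenoxy)benzaldehyde F1. NBS would brominate the formyl-free ring to 4-(2-bromo-3,4,5-trimethoxyphenoxy)-3,5-dimethoxybenzaldehyde F2. Baeyer–Villiger oxidation would give 4-(2-bromo-3,4,5-trimethoxyphenoxy)-3,5-dimethoxyphenyl formate F3, and methanolysis 4-(2-bromo-3,4,5-trimethoxyphenoxy)-3,5-dimethoxyphenol F4. Copper-catalysed O-arylation of F4 with an excess of purchased 2-iodo-1,3,5-trimethoxybenzene (COc1cc(OC)c(I)c(OC)c1), the iodide reacting before the hindered bromide, would give 2-(2-bromo-3,4,5-trimethoxyphenoxy)-1,3-dimethoxy-5-(2,4,6-trimethoxyphenoxy)benzene F5. Coupling of F5 with 35 as in step 17 would give the permethylated eight-ring ether F6, and BBr3 would convert it into 37.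

Step 17. Substitution at the bromide of 21, flanked by a 2,6-disubstituted aryloxy group and a methoxy group on an electron-rich ring, may be slow enough for protodebromination of 21 and oxidative degradation of the phenoxide of 35 to take over at 110 °C. The fallback reverses the roles of the two fragments; it sets out from 21 and 35 and comes back at 36. Hydroxylation of 21 (Pd2(dba)3, 2-di-tert-butylphosphino-2′,4′,6′-triisopropylbiphenyl, KOH, 1,4-dioxane–water, 100 °C) would give 6-[2-ethoxy-6-methoxy-4-(2,4,6-trimethoxyphenoxy)phenoxy]-2,3,4-trimethoxyphenol F7. Triflic anhydride and pyridine would convert 35 into the five-ring aryl triflate F8, whose sulfonate sits on an unhindered carbon. Palladium-catalysed C–O coupling of the hindered phenol F7 with F8 (Pd(OAc)2, the same biarylphosphine, K3PO4, toluene, 100 °C) would give 36.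

Step 4. Ketene 7 may dimerise or be consumed by amine-promoted oligomerisation faster than it adds to 6, and 8 may degrade by enolisation at C4 in the presence of Et3N. The fallback builds the four-membered ring from a squarate and attaches ring C afterwards; it sets out from 2 and purchased diethyl squarate (CCOC1=C(OCC)C(=O)C1=O) and comes back at 8. Reduction with LiAlH(OtBu)3 at −78 °C would give 2,3-diethoxy-4-hydroxycyclobut-2-en-1-one F9. Acid-promoted loss of ethanol would give 3-ethoxycyclobut-3-ene-1,2-dione F10. Reduction of the more electrophilic carbonyl (NaBH4, CeCl3·7H2O, MeOH, −78 °C) would give 3-ethoxy-4-hydroxycyclobut-2-en-1-one F11. A Mitsunobu etherification of F11 with 2 (PPh3, diisopropyl azodicarboxylate, THF, 0 °C) would give 8.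

Step 18. Twenty-one ethers must be cleaved; partly dealkylated boron aryloxides may precipitate from CH2Cl2 and escape further reaction, and the free pyrogallol rings may oxidise during work-up and chromatography. The fallback isolates the product as a stable derivative; it sets out from 36 and comes back at 37. The crude product of the BBr3 treatment would be acetylated (Ac2O, pyridine, 4-dimethylaminopyridine) to the henicosaacetate of the target F12, which can be purified on silica and checked for complete dealkylation. Acid-catalysed methanolysis in degassed methanol would then release 37 under oxygen-free conditions.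

## Further compounds

F1 | step 7 | 3,5-dimethoxy-4-(3,4,5-trimethoxyphenoxy)benzaldehyde | O=Cc1cc(OC)c(Oc2cc(OC)c(OC)c(OC)c2)c(OC)c1
F2 | step 7 | 4-(2-bromo-3,4,5-trimethoxyphenoxy)-3,5-dimethoxybenzaldehyde | O=Cc1cc(OC)c(Oc2cc(OC)c(OC)c(OC)c2Br)c(OC)c1
F3 | step 7 | 4-(2-bromo-3,4,5-trimethoxyphenoxy)-3,5-dimethoxyphenyl formate | O=COc1cc(OC)c(Oc2cc(OC)c(OC)c(OC)c2Br)c(OC)c1
F4 | step 7 | 4-(2-bromo-3,4,5-trimethoxyphenoxy)-3,5-dimethoxyphenol | Oc1cc(OC)c(Oc2cc(OC)c(OC)c(OC)c2Br)c(OC)c1
F5 | step 7 | 2-(2-bromo-3,4,5-trimethoxyphenoxy)-1,3-dimethoxy-5-(2,4,6-trimethoxyphenoxy)benzene | COc1cc(OC)c(Oc2cc(OC)c(Oc3cc(OC)c(OC)c(OC)c3Br)c(OC)c2)c(OC)c1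
F6 | step 7 | permethylated eight-ring ether ABCDEFGH | COc1cc(OC)c(Oc2cc(OC)c(Oc3cc(OC)c(OC)c(OC)c3Oc3cc(OC)c(Oc4cc(OC)c(OC)c(OC)c4Oc4cc(OC)c(Oc5cc(OC)c(OC)c(OC)c5Oc5cc(OC)c(OC)c(OC)c5)c(OC)c4)c(OC)c3)c(OC)c2)c(OC)c1
F7 | step 17 | 6-[2-ethoxy-6-methoxy-4-(2,4,6-trimethoxyphenoxy)phenoxy]-2,3,4-trimethoxyphenol | CCOc1cc(Oc2c(OC)cc(OC)cc2OC)cc(OC)c1Oc1cc(OC)c(OC)c(OC)c1O
F8 | step 17 | five-ring aryl triflate DEFGH (triflate on C1 of ring D) | O=S(=O)(Oc1cc(OC)c(Oc2cc(OC)c(OC)c(OC)c2Oc2cc(OC)c(Oc3cc(OC)c(OC)c(OC)c3Oc3cc(OC)c(OC)c(OC)c3)c(OC)c2)c(OC)c1)C(F)(F)F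
F9 | step 4 | 2,3-diethoxy-4-hydroxycyclobut-2-en-1-one (racemic) | O=C1C(OCC)=C(OCC)C1O
F10 | step 4 | 3-ethoxycyclobut-3-ene-1,2-dione | O=C1C=C(OCC)C1=O
F11 | step 4 | 3-ethoxy-4-hydroxycyclobut-2-en-1-one (racemic) | O=C1C=C(OCC)C1O
F12 | step 18 | henicosaacetate of the target | CC(=O)Oc1cc(OC(C)=O)c(Oc2cc(OC(C)=O)c(Oc3cc(OC(C)=O)c(OC(C)=O)c(OC(C)=O)c3Oc3cc(OC(C)=O)c(Oc4cc(OC(C)=O)c(OC(C)=O)c(OC(C)=O)c4Oc4cc(OC(C)=O)c(Oc5cc(OC(C)=O)c(OC(C)=O)c(OC(C)=O)c5Oc5cc(OC(C)=O)c(OC(C)=O)c(OC(C)=O)c5)c(OC(C)=O)c4)c(OC(C)=O)c3)c(OC(C)=O)c2)c(OC(C)=O)c1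
A1 | alternative 1 | seven-ring aryl iodide ABCDEFG (iodine on C6 of ring G) | COc1cc(OC)c(Oc2cc(OC)c(Oc3cc(OC)c(OC)c(OC)c3Oc3cc(OC)c(Oc4cc(OC)c(OC)c(OC)c4Oc4cc(OC)c(Oc5cc(OC)c(OC)c(OC)c5I)c(OC)c4)c(OC)c3)c(OC)c2)c(OC)c1
A2 | alternative 1 | six-ring phenol ABCDEF (hydroxyl on C4 of ring F) | COc1cc(OC)c(Oc2cc(OC)c(Oc3cc(OC)c(OC)c(OC)c3Oc3cc(OC)c(Oc4cc(OC)c(OC)c(OC)c4Oc4cc(OC)c(O)c(OC)c4)c(OC)c3)c(OC)c2)c(OC)c1
A3 | alternative 1 | 3,4,5-trimethoxy-2-(trimethylsilyl)phenyl trifluoromethanesulfonate | COc1cc(OS(=O)(=O)C(F)(F)F)c([Si](C)(C)C)c(OC)c1OC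
A4 | alternative 1 | 3,4,5-trimethoxybenzyne | COC1=C(OC)C(OC)=CC#C1
A5 | alternative 2 | 2-[4-(benzyloxy)-3,5-dimethoxyphenoxy]benzene-1,3,5-triol | Oc1cc(O)c(Oc2cc(OC)c(OCc3ccccc3)c(OC)c2)c(O)c1
A6 | alternative 2 | methyl 6-[4-(benzyloxy)-3,5-dimethoxyphenoxy]-3,5-dioxohexanoate | COC(=O)CC(=O)CC(=O)COc1cc(OC)c(OCc2ccccc2)c(OC)c1
A7 | alternative 2 | 6-{[4-(benzyloxy)-3,5-dimethoxyphenoxy]methyl}-4-hydroxy-2H-pyran-2-one | O=C1C=C(O)C=C(COc2cc(OC)c(OCc3ccccc3)c(OC)c2)O1
A8 | alternative 3 | 2-[4-(benzyloxy)-2,6-dimethoxyphenoxy]-4,5,6-trimethoxyphenol | Oc1c(OC)c(OC)c(OC)cc1Oc1c(OC)cc(OCc2ccccc2)cc1OC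
A9 | alternative 3 | 4-{(Z)-2-[4-(benzyloxy)-2,6-dimethoxyphenoxy]ethenyl}-2,3,4-trimethoxycyclobut-2-en-1-one (racemic) | O=C1C(OC)=C(OC)C1(OC)/C=C\Oc1c(OC)cc(OCc2ccccc2)cc1OC
A10 | alternative 3 | dimethyl squarate (3,4-dimethoxycyclobut-3-ene-1,2-dione) | COC1=C(OC)C(=O)C1=O
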